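**Retrosynthetic overview**
- Lespeflorin C5 ⇒ cut the Cα–O bond. The last step is an enantioselective hydroxylation of the α-deoxy dihydrochalcone, and it sets the only stereocentre (S).
- C5'-prenyl dihydrochalcone ⇒ its 4'-O-prenyl ether by an O→C [1,3] prenyl shift. The ether comes from the trihydroxy dihydrochalcone and prenyl bromide (C–O bond at the most acidic phenol).
- Trihydroxy dihydrochalcone ⇒ 2-methylresorcinol + phloretic acid (Friedel–Crafts acylation).
- No ring is formed. Both benzene rings are bought in with the two starting materials.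

Assumption: the (+)-oxaziridine is taken to induce the same sense on the poly-anion as it does on Z-enolates of simple aryl alkyl ketones (S carbinol). The (−)-reagent is equally available if the sense turns out reversed.

Primed locants refer to the acyl-bearing ring.

**Step 1**
Reactants: 1 2-methylresorcinol; 2 3-(4-hydroxyphenyl)propanoic acid (phloretic acid)
Product: 3 1-(2,4-dihydroxy-3-methylphenyl)-3-(4-hydroxyphenyl)propan-1-one
Conditions: BF3·OEt2 (as solvent), 85 °C, 2 h; aq NaOAc work-up
Reagents that add atoms: none
Why: Friedel–Crafts (Nencki-type) acylation in which the BF3-activated acid attacks the only doubly activated position of 1 (C4 = C6, ortho/para to the two OH groups), and boron chelation of the resulting o-hydroxy ketone prevents a second acylation.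

**Step 2**
Reactants: 3 1-(2,4-dihydroxy-3-methylphenyl)-3-(4-hydroxyphenyl)propan-1-one; 4 prenyl bromide
Product: 5 1-[2-hydroxy-3-methyl-4-(3-methylbut-2-en-1-yloxy)phenyl]-3-(4-hydroxyphenyl)propan-1-one
Conditions: 4 (1.05 equiv), K2CO3 (1.1 equiv), acetone, reflux, 6 h
Reagents that add atoms: prenyl bromide (compound 4), CC(C)=CCBr
Why: Williamson etherification in which one equivalent of weak base ionises only the 4'-OH (para-acyl vinylogous acid, pKa about 8), because the 2'-OH is hydrogen-bonded to the ketone and the B-ring phenol (pKa about 10) stays protonated, so SN2 on the primary allylic bromide gives the 4'-ether.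

**Step 3**
Reactants: 5 1-[2-hydroxy-3-methyl-4-(3-methylbut-2-en-1-yloxy)phenyl]-3-(4-hydroxyphenyl)propan-1-one
Product: 6 1-[2,4-dihydroxy-3-methyl-5-(3-methylbut-2-en-1-yl)phenyl]-3-(4-hydroxyphenyl)propan-1-one
Conditions: Montmorillonite K10 (100 wt%), CH2Cl2, 0 °C → rt, 3 h
Reagents that add atoms: none
Why: Acid-clay-promoted formal [1,3] O→C prenyl shift (tight ion pair, Friedel–Crafts-type recombination) that returns the prenyl unit through its primary terminus to an ortho carbon, and since C3' is blocked by methyl only C5' can accept it.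

**Step 4 (key step)**
Reactants: 6 1-[2,4-dihydroxy-3-methyl-5-(3-methylbut-2-en-1-yl)phenyl]-3-(4-hydroxyphenyl)propan-1-one
Product: 9 lespeflorin C5 [(2S)-1-[2,4-dihydroxy-3-methyl-5-(3-methylbut-2-en-1-yl)phenyl]-2-hydroxy-3-(4-hydroxyphenyl)propan-1-one], via tetralithium Z-enolate 7 (not isolated), via tetralithium alkoxide 8 (not isolated)
Conditions: LiHMDS (4.3 equiv), THF, −78 → −10 °C, 2 h; (+)-[(8,8-dichlorocamphoryl)sulfonyl]oxaziridine (1.15 equiv), THF, −78 °C, 1 h; AcOH (5 equiv), −78 °C
Reagents that add atoms: (+)-[(8,8-dichlorocamphoryl)sulfonyl]oxaziridine, CC1(C)[C@@H]2CC[C@]13CS(=O)(=O)N4O[C@@]34C2(Cl)Cl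
Why: Proposed new method: reagent-controlled enantioselective hydroxylation of a fully unprotected polyphenolic ketone as its tetra-anion, in which LiHMDS removes the three phenolic protons and then one α-CH2 proton, a lithium bridging the 2'-phenoxide and the enolate oxygen holds a planar six-membered chelate that allows only the Z(O)-enolate, the enolate carbon is by far the most nucleophilic site and attacks the oxaziridine oxygen in an open SN2-type transition state whose dichlorocamphor skeleton leaves only the Cα Si face open (giving S), phenoxides and the prenyl alkene are inert to N-sulfonyloxaziridines at −78 °C, the hindered ketimine by-product does not add to the enolate, and the product remains a non-enolisable lithium alkoxide until the cold AcOH quench so it cannot racemise; the closest known reaction types are the Davis asymmetric enolate hydroxylation of O-protected aryl alkyl ketones and the C-selective trapping of polylithiated hydroxyacetophenones with acyl chlorides.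

**Compound list**
1 | 2-methylresorcinol (2-methylbenzene-1,3-diol) | Cc1c(O)cccc1O | starting material
2 | phloretic acid, 3-(4-hydroxyphenyl)propanoic acid | OC(=O)CCc1ccc(O)cc1 | starting material
3 | 1-(2,4-dihydroxy-3-methylphenyl)-3-(4-hydroxyphenyl)propan-1-one | Cc1c(O)ccc(C(=O)CCc2ccc(O)cc2)c1O | intermediate
4 | prenyl bromide (1-bromo-3-methylbut-2-ene) | CC(C)=CCBr | starting material
5 | 4'-O-prenyl ether: 1-[2-hydroxy-3-methyl-4-(3-methylbut-2-en-1-yloxy)phenyl]-3-(4-hydroxyphenyl)propan-1-one | CC(C)=CCOc1ccc(C(=O)CCc2ccc(O)cc2)c(O)c1C | intermediate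
6 | 5'-C-prenyl dihydrochalcone: 1-[2,4-dihydroxy-3-methyl-5-(3-methylbut-2-en-1-yl)phenyl]-3-(4-hydroxyphenyl)propan-1-one | CC(C)=CCc1cc(C(=O)CCc2ccc(O)cc2)c(O)c(C)c1O | intermediate
7 | tetralithium salt of 6: three phenoxides plus the Z(O)-enolate (not isolated) | [Li+].[Li+].[Li+].[Li+].CC(C)=CCc1cc(/C([O-])=C/Cc2ccc([O-])cc2)c([O-])c(C)c1[O-] | intermediate
8 | tetralithium salt of 9: three phenoxides plus the (S)-α-alkoxide (not isolated) | [Li+].[Li+].[Li+].[Li+].CC(C)=CCc1cc(C(=O)[C@@H]([O-])Cc2ccc([O-])cc2)c([O-])c(C)c1[O-] | intermediate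
9 | lespeflorin C5, (2S)-α-hydroxy dihydrochalcone | CC(C)=CCc1cc(C(=O)[C@@H](O)Cc2ccc(O)cc2)c(O)c(C)c1O | target

**Totals**
Total step count: 4. Longest linear sequence: 4.

**Three steps most likely to fail**

*Step 4 (the new method).*
- Risks: the tetra-anion may dissolve poorly or enolise incompletely. The ee may be lower for an aggregated lithium poly-anion. Excess oxidant may cause some hydroxylative dearomatisation of the A-ring bis-phenoxide.
- Fallback (known chemistry): it sets out from 6 and comes back to the route at 9. All three phenols are silylated (TBSOTf, 2,6-lutidine, CH2Cl2, 0 °C) to give the tris-TBS ether F1. Its sodium Z-enolate (NaHMDS, THF, −78 °C) then undergoes the standard Davis hydroxylation with the same (+)-oxaziridine to give the (S)-α-hydroxy tris-TBS ether F2. Buffered desilylation (TBAF/AcOH, THF, 0 °C) releases 9 without epimerisation. This costs two extra steps.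

*Step 3.*
- Risks: the clay shift is dissociative. It can lose the prenyl group back to 3, pass it to the B-ring phenol, or cyclise 6 to the 2,2-dimethylchroman.
- Fallback: it sets out from 3 and comes back at 6, replacing the ionic shift by a concerted one. Pd(PPh3)4-catalysed Tsuji–Trost O-alkylation with tert-butyl 2-methylbut-3-en-2-yl carbonate (THF, 0 °C) gives the 4'-O-(1,1-dimethylallyl) ether F3. Its aromatic Claisen rearrangement (N,N-diethylaniline, 120 °C) inverts the allyl unit and delivers a normal prenyl group to C5', the only free ortho carbon.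

*Step 2.*
- Risks: the 4'-OH and the B-ring OH may be discriminated incompletely, giving bis-ether or the wrong mono-ether.
- Fallback: it sets out from 3 and comes back at 6, skipping 5 and relying on ring nucleophilicity instead of phenol acidity. Direct Friedel–Crafts C-prenylation with 2-methylbut-3-en-2-ol and BF3·OEt2 in dioxane at rt attacks C5', which is ortho and para to the two A-ring hydroxyls. This is one step shorter, but yields for this reaction type are typically only 20–35% and chroman and B-ring isomers must be separated, so it is held in reserve. It makes no compound outside the list (none, F0).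

**Further compounds**
F1 | step 4 | tris-TBS ether of 6: 1-[2,4-bis(tert-butyldimethylsilyloxy)-3-methyl-5-(3-methylbut-2-en-1-yl)phenyl]-3-[4-(tert-butyldimethylsilyloxy)phenyl]propan-1-one | CC(C)=CCc1cc(C(=O)CCc2ccc(O[Si](C)(C)C(C)(C)C)cc2)c(O[Si](C)(C)C(C)(C)C)c(C)c1O[Si](C)(C)C(C)(C)C
F2 | step 4 | (2S)-α-hydroxy tris-TBS ether (tris-TBS ether of 9) | CC(C)=CCc1cc(C(=O)[C@@H](O)Cc2ccc(O[Si](C)(C)C(C)(C)C)cc2)c(O[Si](C)(C)C(C)(C)C)c(C)c1O[Si](C)(C)C(C)(C)C
F3 | step 3 | 4'-O-(1,1-dimethylallyl) ether: 1-[2-hydroxy-3-methyl-4-(2-methylbut-3-en-2-yloxy)phenyl]-3-(4-hydroxyphenyl)propan-1-one | C=CC(C)(C)Oc1ccc(C(=O)CCc2ccc(O)cc2)c(O)c1C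
F0 | step 2 | none | none
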